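A leftover is what to watch in the north flask. From 1.33 h to 2.50 h, X goes from 24% to 21% and E from 19% to 15%, steps close to the scatter of 2 percentage points. So we take X and E as a fast pair that has settled, and we carry one number: the pool ratio 0.769, the summed E over the summed X of these late north readings, c_E/c_X. The same ratio in the west run, with 1.8 equiv of Q, reads 0.919 from 2.00 h on. The ratio holds no Q, so it tells how the pool splits, not what stopped L.

common to all: X 0.050 M

| flask | Q | remark | time |
|---|---|---|---|
| north | 1.2 equiv (fed, over 2.5 min) | the very flask that is asked about, followed so far |  |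
| west | 1.8 equiv (fed, over 2.5 min) | run made earlier |  |
| flask | 1.20 equiv (fed, over 2.5 min) |  | 5.0 h |

| run | time / h | X / % | L / % | E / % |
|---|---|---|---|---|
| north | 0.417 | 35 | 37 | 25 |
| north | 0.833 | 27 | 56 | 17 |
| north | 1.33 | 24 | 57 | 19 |
| north | 1.50 | 22 | 56 | 20 |
| north | 2.00 | 24 | 63 | 16 |
| north | 2.50 | 21 | 61 | 15 |
| west | 0.417 | 34 | 44 | 21 |
| west | 0.667 | 22 | 55 | 12 |
| west | 1.00 | 16 | 59 | 15 |
| west | 2.00 | 14 | 68 | 12 |
| west | 3.00 | 14 | 66 | 10 |
| west | 5.00 | 9 | 71 | 12 |

(standard deviation of a reading: 2 percentage points)

- a reading or a percentage of L counts all its forms, free or not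
- the reaction counts as stopped when no species that holds the X changes by six tenths of a point or more over the second half of the time

1. the state of affairs at 5.0 h: stopped, and by what, or still going (it is still moving / forward and back rates have come level / Q has run out first / all of X has reacted)
2. share of the X used up at 5.0 h
3. L at 5.0 h, in percent of the X charged
4. E at 5.0 h, in percent of the X charged

Two ends of the north flask can be done in the head. With no L formed, the pool is the whole charge, and X stands at 56.5% with E at 43.5%. With the whole pool turned into L, X and E both stand at nothing. The real flask lies on the line between, and L places it. We take the mean of the last two north readings, 62.0%. The pool ratio splits the rest, so our reckoning for 5.0 h is X 21.5% and E 16.5%.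

The forecast says forward and back rates have come level, with conversion 78%, L 61% and E 17%. Its L is lower than ours. It wrote: “These agree, so forward and back rates have come level”.

At 5.0 h the flask stands thus: Q has run out first, with 0% of its charge left; conversion is 79.2%, L 59.0%, E 16.6%.

    X ⇌ E (K = 0.800, k = 0.00210 /s)
    Q → Z (k = 0.00230 /s)
    E + Z → L (k = 0.0590 /M/s)
    2 Z → G (k = 0.0220 /M/s)
    Q + L → J (k = 0.0460 /M/s)
    D ⇌ L, rate k6*(cs6 - [L]) while solid is left; crystals form when [L] > cs6 (solubility = 2.10 mM, k = 0.0990 /s)

Q is the limiting reagent of this flask, at 0% of its charge. X and E relax with a half-life of 2.44 min, shorter than the 0.14 h in which Z takes E at 0.102 h. This flask ends with c_E/c_X at 0.800. With our 0.769, what L and J 3.61% leave gives X 21.2%, and the flask holds 20.8%. In the flask charged with 0.300 equiv of Q, L 24.0% and J 0.643% give X 42.6% by the same reckoning, and it holds 41.8%.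

The readings stem from a simulated flask from invented constants; the scatter is artificial.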